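Hardest feature: rings A and B are the same 1-alkyl-2,3,4,5-tetraoxygenated C6 unit, so a late oxidation to the quinone cannot tell them apart. The only stereocentre, C3, also becomes labile once it sits next to the quinone.
Enabling feature: C2'(=O)-C3'(OMe)=C4'(OMe)-C5'(=O) of ring B and C8a(O)-C8(OMe)-C7(OMe)-C6(OMe) of ring A are each the C4O4 core of dimethyl squarate. C1'=C6'H maps onto a terminal alkyne and C4a=C5H onto a vinyl iodide.
Cuts: C1'-C2' and C5'-C6' (ring B), then O1-C2 (pyran), then C4a-C8a and C5-C6 (ring A). What remains is an acyclic C6 enyne and two molecules of squarate, so no arene is bought.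
Forward: ring A forms first (4π opening/6π closure of an alkenylcyclobutenone), then the pyran (Mitsunobu). Ring B forms last (4π opening/Moore cyclization of an alkynylcyclobutenone) and is born as the quinone in a neutral, oxidant-free isomerisation.
Stereochemistry: C3 is set once, by Rh-catalysed asymmetric conjugate alkynylation of an achiral enal, and is a spectator in every later step.

Key step: step 9

Assumption: the target SMILES is read as the (3S)-isoflavanquinone; (R)-DTBM-SEGPHOS is assigned in step 2 by analogy with the facial model for Rh/biaryl-bisphosphine 1,4-additions to (E)-acceptors, and if the sense is opposite the equally available (S)-ligand is used with no other change.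

Step 1
Reactants: 1 (tert-butyldimethylsilyloxy)acetaldehyde; 2 (triphenylphosphoranylidene)acetaldehyde
Product: 3 (E)-4-[(tert-butyldimethylsilyl)oxy]but-2-enal
Conditions: toluene, 80 °C
Reagents that add atoms: none
Why: Wittig olefination with the stabilised formyl ylide should give the (E)-enal and stop after one homologation, because the product enal is less electrophilic than the α-silyloxy aldehyde.

Step 2
Reactants: 3 (E)-4-[(tert-butyldimethylsilyl)oxy]but-2-enal; 4 (triisopropylsilyl)acetylene
Product: 5 (3S)-3-{[(tert-butyldimethylsilyl)oxy]methyl}-5-(triisopropylsilyl)pent-4-ynal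
Conditions: [Rh(OAc)(C2H4)2]2 (cat.), (R)-DTBM-SEGPHOS (cat.), MeOH, 40 °C
Reagents that add atoms: none
Why: In this Rh(I)-catalysed asymmetric conjugate alkynylation of a β-alkyl enal, the bulky silyl group and ligand suppress alkyne dimerisation and 1,2-addition, the alkynyl-rhodium species inserts the enal C=C on the face left open by the bisphosphine and so sets C3 as (S), and protonation of the oxa-π-allyl rhodium releases the aldehyde.

Step 3
Reactants: 5 (3S)-3-{[(tert-butyldimethylsilyl)oxy]methyl}-5-(triisopropylsilyl)pent-4-ynal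
Product: 6 (1E,4S)-4-{[(tert-butyldimethylsilyl)oxy]methyl}-1-iodo-6-(triisopropylsilyl)hex-1-en-5-yne
Conditions: CrCl2 (excess), CHI3, THF, 0 °C to rt
Reagents that add atoms: iodoform, C(I)(I)I
Why: Takai olefination turns the aldehyde carbon (future C4a) into an (E)-vinyl iodide under non-basic conditions that leave both silyl groups and the β-stereocentre alone, and a minor (Z)-isomer is tolerable because both alkene carbons end up in the arene.

Step 4
Reactants: 6 (1E,4S)-4-{[(tert-butyldimethylsilyl)oxy]methyl}-1-iodo-6-(triisopropylsilyl)hex-1-en-5-yne; 7 dimethyl squarate (3,4-dimethoxycyclobut-3-ene-1,2-dione)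
Product: 10 4-[(1E,4S)-4-{[(tert-butyldimethylsilyl)oxy]methyl}-6-(triisopropylsilyl)hex-1-en-5-yn-1-yl]-2,3,4-trimethoxycyclobut-2-en-1-one (both epimers at ring C4), via [(1E,4S)-4-{[(tert-butyldimethylsilyl)oxy]methyl}-6-(triisopropylsilyl)hex-1-en-5-yn-1-yl]lithium 8 (not isolated), via lithium 1-alkenyl-2,3-dimethoxy-4-oxocyclobut-2-en-1-olate 9 (not isolated)
Conditions: t-BuLi (2.1 equiv), Et2O, −78 °C; cannulate into 7, THF, −78 °C; MeOTf (3 equiv, the excess covers LiI), −78 to 0 °C
Reagents that add atoms: methyl trifluoromethanesulfonate, COS(=O)(=O)C(F)(F)F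
Why: Iodine–lithium exchange with retention of geometry, 1,2-addition to one squarate carbonyl and O-methylation of the tertiary alkoxide in the same flask form the standard entry to 4-alkenyl-4-alkoxycyclobutenones; the trap installs the future 6-OMe and so distinguishes O6 from the future O1, and the new carbinol centre is destroyed in step 5.

Step 5
Reactants: 10 4-alkenyl-2,3,4-trimethoxycyclobut-2-en-1-one
Product: 13 6-[(2S)-2-{[(tert-butyldimethylsilyl)oxy]methyl}-4-(triisopropylsilyl)but-3-yn-1-yl]-2,3,4-trimethoxyphenol, via (Z,E)-dienylketene O=C=C(OMe)-C(OMe)=C(OMe)-CH=CH-CH2R 11 (not isolated), via 6-alkyl-2,3,4-trimethoxycyclohexa-2,4-dien-1-one 12 (not isolated)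
Conditions: p-xylene (degassed, dilute), 138 °C, Ar
Reagents that add atoms: none
Why: In this thermal cyclobutenone benzannulation, conrotatory 4π opening with the methoxy group rotating outward places the alkenyl group cis to the ketene, 6π electrocyclisation forms C4a-C8a, and tautomerisation of the dienone gives ring A with its only free OH at C8a, where the pyran must close.

Step 6
Reactants: 13 6-[(2S)-2-{[(tert-butyldimethylsilyl)oxy]methyl}-4-(triisopropylsilyl)but-3-yn-1-yl]-2,3,4-trimethoxyphenol
Product: 14 6-[(2S)-2-(hydroxymethyl)but-3-yn-1-yl]-2,3,4-trimethoxyphenol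
Conditions: TBAF (3 equiv), THF, 0 °C to rt
Reagents that add atoms: none
Why: Fluoride-mediated desilylation cleaves the O–TBS and the C(sp)–TIPS bonds in one operation, and the merely propargylic C3–H is not acidic enough to be affected.

Step 7
Reactants: 14 6-[(2S)-2-(hydroxymethyl)but-3-yn-1-yl]-2,3,4-trimethoxyphenol
Product: 15 (3S)-3-ethynyl-6,7,8-trimethoxychroman
Conditions: PPh3, DIAD, THF (dilute), 0 °C to rt
Reagents that add atoms: none
Why: Intramolecular Mitsunobu etherification (6-exo-tet attack of the C8a phenoxide on the activated primary C2) closes the pyran at the CH2 next to C3, so the stereocentre is untouched.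

Step 8
Reactants: 15 (3S)-3-ethynyl-6,7,8-trimethoxychroman; 7 dimethyl squarate
Product: 18 4-hydroxy-2,3-dimethoxy-4-{[(3S)-6,7,8-trimethoxychroman-3-yl]ethynyl}cyclobut-2-en-1-one (both epimers at ring C4), via lithium acetylide of 15 16 (not isolated), via lithium 1-alkynyl-2,3-dimethoxy-4-oxocyclobut-2-en-1-olate 17 (not isolated)
Conditions: n-BuLi (1.0 equiv), THF, −78 °C; add to 7 (1.2 equiv), THF, −78 °C; aq NH4Cl, −78 °C
Reagents that add atoms: none
Why: Deprotonation of the terminal alkyne and 1,2-addition of the acetylide to a squarate carbonyl (inverse addition against double addition) is the standard preparation of 4-alkynyl-4-hydroxycyclobutenones, and the carbinol epimers converge in step 9.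

Step 9
Reactants: 18 4-hydroxy-2,3-dimethoxy-4-{[(3S)-6,7,8-trimethoxychroman-3-yl]ethynyl}cyclobut-2-en-1-one
Product: 21 abruquinone B, 2,3-dimethoxy-5-[(3S)-6,7,8-trimethoxychroman-3-yl]cyclohexa-2,5-diene-1,4-dione, via (Z)-enynylketene O=C=C(OMe)-C(OMe)=C(OH)-C≡C-R 19 (not isolated), via aromatic 1,4-diradical (phenoxyl O on C2', σ-radical on C6', OH on C5') 20 (not isolated)
Conditions: p-xylene (degassed, 0.01 M), 138 °C, Ar, dark
Reagents that add atoms: none
Why: Heating opens the strained cyclobutenone by conrotatory 4π electrocyclic reaction in which the C4 hydroxyl rotates outward and the alkynyl group inward, giving enynylketene 19. The ketene carbon then bonds to the distal alkyne carbon (Moore cyclization, the ketene analogue of the Myers–Saito enyne–allene cyclization), a formal 6-endo-dig closure that makes ring B as diradical 20, and transfer of the hydroxyl hydrogen to C6' gives the quinone directly at its final oxidation level. The closest known reaction type is the thermal rearrangement of 4-alkynyl-4-hydroxy-2,3-dialkoxycyclobutenones bearing alkyl-substituted alkynes to 5-alkyl-2,3-dialkoxy-1,4-benzoquinones. No new stereocentre forms; C3 stays sp3 and is not flanked by an acidifying group until the last bond is made, and because the medium is neutral, aprotic and free of oxidant, neither epimerisation through the quinone methide tautomer nor oxidative demethylation of ring A (whose O1/6-OMe para pair is as oxidisable as any ring-B precursor) should occur. The selectivity needed is six- over five-membered closure (quinone against 2-alkylidenecyclopentene-1,3-dione); it is secured by the sp3 substituent C3 on the alkyne, which gives no stabilisation to the exocyclic vinyl radical of the five-ring path, and the regiochemistry is fixed because the alkyne carbon bearing C3 becomes C1' and the carbinol carbon becomes C5'.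

Compound list
1 | (tert-butyldimethylsilyloxy)acetaldehyde | CC(C)(C)[Si](C)(C)OCC=O | starting material
2 | (triphenylphosphoranylidene)acetaldehyde | O=CC=P(c1ccccc1)(c1ccccc1)c1ccccc1 | starting material
3 | (E)-4-[(tert-butyldimethylsilyl)oxy]but-2-enal | CC(C)(C)[Si](C)(C)OC/C=C/C=O | intermediate
4 | (triisopropylsilyl)acetylene | C#C[Si](C(C)C)(C(C)C)C(C)C | starting material
5 | (3S)-3-{[(tert-butyldimethylsilyl)oxy]methyl}-5-(triisopropylsilyl)pent-4-ynal | CC(C)[Si](C(C)C)(C(C)C)C#C[C@H](CC=O)CO[Si](C)(C)C(C)(C)C | intermediate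
6 | (1E,4S)-4-{[(tert-butyldimethylsilyl)oxy]methyl}-1-iodo-6-(triisopropylsilyl)hex-1-en-5-yne | CC(C)[Si](C(C)C)(C(C)C)C#C[C@H](C/C=C/I)CO[Si](C)(C)C(C)(C)C | intermediate
7 | dimethyl squarate | COC1=C(OC)C(=O)C1=O | starting material
8 | (E)-vinyllithium from 6 | CC(C)[Si](C(C)C)(C(C)C)C#C[C@H](C/C=C/[Li])CO[Si](C)(C)C(C)(C)C | intermediate
9 | lithium alkoxide of the alkenyl–squarate adduct | CC(C)[Si](C(C)C)(C(C)C)C#C[C@H](C/C=C/C1(O[Li])C(OC)=C(OC)C1=O)CO[Si](C)(C)C(C)(C)C | intermediate
10 | 4-[(1E,4S)-alkenyl]-2,3,4-trimethoxycyclobut-2-en-1-one | CC(C)[Si](C(C)C)(C(C)C)C#C[C@H](C/C=C/C1(OC)C(OC)=C(OC)C1=O)CO[Si](C)(C)C(C)(C)C | intermediate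
11 | (Z,E)-dienylketene | CC(C)[Si](C(C)C)(C(C)C)C#C[C@H](C/C=C/C(OC)=C(OC)\C(OC)=C=O)CO[Si](C)(C)C(C)(C)C | intermediate
12 | 6-alkyl-2,3,4-trimethoxycyclohexa-2,4-dien-1-one | CC(C)[Si](C(C)C)(C(C)C)C#C[C@H](CC1C=C(OC)C(OC)=C(OC)C1=O)CO[Si](C)(C)C(C)(C)C | intermediate
13 | 6-[(2S)-2-{[(tert-butyldimethylsilyl)oxy]methyl}-4-(triisopropylsilyl)but-3-yn-1-yl]-2,3,4-trimethoxyphenol | CC(C)[Si](C(C)C)(C(C)C)C#C[C@H](Cc1cc(OC)c(OC)c(OC)c1O)CO[Si](C)(C)C(C)(C)C | intermediate
14 | 6-[(2S)-2-(hydroxymethyl)but-3-yn-1-yl]-2,3,4-trimethoxyphenol | C#C[C@H](Cc1cc(OC)c(OC)c(OC)c1O)CO | intermediate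
15 | (3S)-3-ethynyl-6,7,8-trimethoxychroman | C#C[C@H]1COc2c(cc(OC)c(OC)c2OC)C1 | intermediate
16 | lithium acetylide of 15 | [Li]C#C[C@H]1COc2c(cc(OC)c(OC)c2OC)C1 | intermediate
17 | lithium alkoxide of the alkynyl–squarate adduct | [Li]OC1(C#C[C@H]2COc3c(cc(OC)c(OC)c3OC)C2)C(OC)=C(OC)C1=O | intermediate
18 | 4-hydroxy-2,3-dimethoxy-4-{[(3S)-6,7,8-trimethoxychroman-3-yl]ethynyl}cyclobut-2-en-1-one | OC1(C#C[C@H]2COc3c(cc(OC)c(OC)c3OC)C2)C(OC)=C(OC)C1=O | intermediate
19 | (Z)-enynylketene | O=C=C(OC)/C(OC)=C(O)\C#C[C@H]1COc2c(cc(OC)c(OC)c2OC)C1 | intermediate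
20 | aromatic 1,4-diradical | COc1c(OC)c([O])c([C@H]2COc3c(cc(OC)c(OC)c3OC)C2)[c]c1O | intermediate
21 | abruquinone B | COC1=C(OC)C(=O)C([C@H]2COc3c(cc(OC)c(OC)c3OC)C2)=CC1=O | target

Total step count: 9. Longest linear sequence: 9 steps (1 to 21); 7 enters twice.

Steps most likely to fail

Step 9.
- What may go wrong: the ketene/diradical manifold may be diverted. The possibilities are five-membered closure, capture of the C6' σ-radical by solvent or by the nearby ring A before hydrogen transfer, or thermal erosion of the C3 configuration once the quinone is present.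
- Fallback (sets out from 15, returns at 21): ring B would be made by the closed-shell sequence already used for ring A, followed by a mild oxidation.
- Hydrozirconation of 15 with Cp2Zr(H)Cl and iodinolysis would give (3S)-3-[(E)-2-iodoethenyl]-6,7,8-trimethoxychroman F1.
- Treatment with t-BuLi at −78 °C, then 7, then aq NH4Cl would give 4-hydroxy-2,3-dimethoxy-4-{(E)-2-[(3S)-6,7,8-trimethoxychroman-3-yl]ethenyl}cyclobut-2-en-1-one F2.
- Heating in toluene would lead by 4π opening and 6π closure to 2,3-dimethoxy-5-[(3S)-6,7,8-trimethoxychroman-3-yl]benzene-1,4-diol F3.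
- Ag2O in Et2O oxidises a free hydroquinone but not the fully etherified ring A, so it would give 21.

Step 2.
- What may go wrong: the γ-silyloxy enal may show poor facial selectivity, or may undergo competing 1,2-addition or acetal formation in methanol.
- Fallback (sets out from 3 and 4, returns at 5): C3 would be set by an SN2'-selective allylic substitution instead of a 1,4-addition.
- Luche reduction of 3 would give (E)-4-[(tert-butyldimethylsilyl)oxy]but-2-en-1-ol F4.
- ClP(O)(OEt)2 with Et3N and DMAP would give (E)-4-[(tert-butyldimethylsilyl)oxy]but-2-en-1-yl diethyl phosphate F5.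
- Metalation of 4 with DIBAL-H (cat. Et3N) would give diisobutyl[(triisopropylsilyl)ethynyl]aluminium F6.
- Under chiral NHC–Cu catalysis this should displace the phosphate at the γ-carbon to give (3S)-3-{[(tert-butyldimethylsilyl)oxy]methyl}-5-(triisopropylsilyl)pent-1-en-4-yne F7.
- Chemoselective hydroboration of the terminal alkene with 9-BBN and oxidation with NaBO3 would give (3S)-3-{[(tert-butyldimethylsilyl)oxy]methyl}-5-(triisopropylsilyl)pent-4-yn-1-ol F8.
- Dess–Martin oxidation would give 5.

Step 4.
- What may go wrong: O-methylation of the hindered tertiary alkoxide may be incomplete, or the alkoxide may fragment on warming, which would lose the differentiation of the two ring-A oxygens.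
- Fallback (sets out from 9, returns at 13): the two oxygens would be told apart after aromatisation, by sterics.
- Quenching 9 with aq NH4Cl at −78 °C would give 4-[(1E,4S)-4-{[(tert-butyldimethylsilyl)oxy]methyl}-6-(triisopropylsilyl)hex-1-en-5-yn-1-yl]-4-hydroxy-2,3-dimethoxycyclobut-2-en-1-one F9.
- Thermolysis as in step 5 would give 5-[(2S)-2-{[(tert-butyldimethylsilyl)oxy]methyl}-4-(triisopropylsilyl)but-3-yn-1-yl]-2,3-dimethoxybenzene-1,4-diol F10.
- In F10 the C6 hydroxyl is flanked by H-5, whereas the C8a hydroxyl is flanked by the branched side chain.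
- One equivalent of MeI with K2CO3 in acetone under argon should therefore methylate the open C6–OH and give 13.

Further compounds
F1 | step 9 | (3S)-3-[(E)-2-iodoethenyl]-6,7,8-trimethoxychroman | I/C=C/[C@H]1COc2c(cc(OC)c(OC)c2OC)C1
F2 | step 9 | 4-hydroxy-2,3-dimethoxy-4-{(E)-2-[(3S)-6,7,8-trimethoxychroman-3-yl]ethenyl}cyclobut-2-en-1-one | OC1(/C=C/[C@H]2COc3c(cc(OC)c(OC)c3OC)C2)C(OC)=C(OC)C1=O
F3 | step 9 | 2,3-dimethoxy-5-[(3S)-6,7,8-trimethoxychroman-3-yl]benzene-1,4-diol | COc1c(OC)c(O)c([C@H]2COc3c(cc(OC)c(OC)c3OC)C2)cc1O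
F4 | step 2 | (E)-4-[(tert-butyldimethylsilyl)oxy]but-2-en-1-ol | CC(C)(C)[Si](C)(C)OC/C=C/CO
F5 | step 2 | (E)-4-[(tert-butyldimethylsilyl)oxy]but-2-en-1-yl diethyl phosphate | CCOP(=O)(OCC)OC/C=C/CO[Si](C)(C)C(C)(C)C
F6 | step 2 | diisobutyl[(triisopropylsilyl)ethynyl]aluminium | CC(C)C[Al](CC(C)C)C#C[Si](C(C)C)(C(C)C)C(C)C
F7 | step 2 | (3S)-3-{[(tert-butyldimethylsilyl)oxy]methyl}-5-(triisopropylsilyl)pent-1-en-4-yne | CC(C)[Si](C(C)C)(C(C)C)C#C[C@H](C=C)CO[Si](C)(C)C(C)(C)C
F8 | step 2 | (3S)-3-{[(tert-butyldimethylsilyl)oxy]methyl}-5-(triisopropylsilyl)pent-4-yn-1-ol | CC(C)[Si](C(C)C)(C(C)C)C#C[C@H](CCO)CO[Si](C)(C)C(C)(C)C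
F9 | step 4 | 4-[(1E,4S)-4-{[(tert-butyldimethylsilyl)oxy]methyl}-6-(triisopropylsilyl)hex-1-en-5-yn-1-yl]-4-hydroxy-2,3-dimethoxycyclobut-2-en-1-one | CC(C)[Si](C(C)C)(C(C)C)C#C[C@H](C/C=C/C1(O)C(OC)=C(OC)C1=O)CO[Si](C)(C)C(C)(C)C
F10 | step 4 | 5-[(2S)-2-{[(tert-butyldimethylsilyl)oxy]methyl}-4-(triisopropylsilyl)but-3-yn-1-yl]-2,3-dimethoxybenzene-1,4-diol | CC(C)[Si](C(C)C)(C(C)C)C#C[C@H](Cc1cc(O)c(OC)c(OC)c1O)CO[Si](C)(C)C(C)(C)C
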